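**Retrosynthetic overview**

1. Numbering as in 1-benzofuran (O1, C2, C3, C3a, C4–C7, C7a). The last bonds made are C5–prenyl (Tsuji–Trost on the β-triketone), C7–prenyl (dearomatizing Claisen shift from O6) and C5–acyl (Friedel–Crafts), all on arene 19.
2. Arene 19 is made in one flask from the acyclic bis(alkynyl ether) 13. A ketene (C6=C3a) adds across the propynyl ether carried by O1, forming C6–C7 and C3a–C7a; the cyclobutenone then opens to a vinylketene and 1,1-dimethoxyethene supplies C4/C5.
3. Enabling feature: the 1,3,5-oxygenated carbocycle (C4=O, C6=O, C7a–O1), whose ring oxygen O1 sits on C7a and is tied back to C3a through C2–C3. C7a/C7 are therefore an alkynyl ether on the C2 oxygen and C6/C3a a ketene, and the three-atom tether fixes the linear ring fusion.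
4. Diyne 13 comes from nerol: Sharpless epoxidation and Payne transposition set C2 and the carbinol carbon; an alkoxyacetylide and an O-alkynylation add the two alkynes.
5. Ring order: dihydrofuran together with a temporary cyclobutenone, then the six-membered ring in the same flask, then dearomatization at C7 and at C5.

Key step: step 9

Remark on the chemistry: the (S,S) pair C2/carbinol carbon of the target is the pattern of an anti-opened (Z)-2,3-epoxide, so nerol and the D-(−)-tartrate catalyst are the source. D-(−)-diisopropyl tartrate, 1,1-dimethoxyethene and tert-butyl 2-methylbut-3-en-2-yl carbonate are taken as purchased reagents.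

**Route**

Step 1
Reactants: 1 nerol, (2Z)-3,7-dimethylocta-2,6-dien-1-ol
Product: 2 [(2R,3S)-3-methyl-3-(4-methylpent-3-en-1-yl)oxiran-2-yl]methanol ((2R,3S)-2,3-epoxynerol)
Conditions: Ti(OiPr)4 (5 mol%), D-(−)-diisopropyl tartrate (6 mol%), t-BuOOH, 4 Å molecular sieves, CH2Cl2, −20 °C
Reagents that add atoms: tert-butyl hydroperoxide, CC(C)(C)OO
Why: Sharpless asymmetric epoxidation of the allylic alcohol; the D-(−)-tartrate catalyst delivers oxygen to the face that gives the (2R,3S)-epoxide, and the remote trisubstituted alkene is not touched.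

Step 2
Reactants: 2 (2R,3S)-2,3-epoxynerol
Product: 3 (2S,3S)-3,7-dimethyloct-6-ene-1,2,3-triol
Conditions: 0.5 M NaOH (aq), t-BuOH, 75 °C
Reagents that add atoms: water, O
Why: Payne rearrangement with opening by hydroxide: the C1 alkoxide inverts C2 and hydroxide opens the terminal epoxide at C1 (direct attack at C2 gives the same triol), so C2 becomes S while the tertiary center keeps its configuration.

Step 3
Reactants: 3 (2S,3S)-3,7-dimethyloct-6-ene-1,2,3-triol
Product: 4 (2S)-6-methyl-2-[(2S)-oxiran-2-yl]hept-5-en-2-ol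
Conditions: NaH (2.2 equiv), 1-(p-toluenesulfonyl)imidazole (1.05 equiv), THF, 0 °C → rt
Reagents that add atoms: none
Why: Selective sulfonylation of the primary hydroxyl and 3-exo-tet displacement by the C2 alkoxide (intramolecular Williamson reaction) should give the terminal epoxide with retention at C2.

Step 4
Reactants: 4 (2S)-6-methyl-2-[(2S)-oxiran-2-yl]hept-5-en-2-ol
Product: 5 triethyl({(2S)-6-methyl-2-[(2S)-oxiran-2-yl]hept-5-en-2-yl}oxy)silane
Conditions: Et3SiOTf, 2,6-lutidine, CH2Cl2, −78 °C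
Reagents that add atoms: triethylsilyl trifluoromethanesulfonate, CC[Si](CC)(CC)OS(=O)(=O)C(F)(F)F
Why: Silylation of the tertiary alcohol with a silyl triflate; the protection is needed because a free hydroxyl would trap the ketene of step 9 as a lactone.

Step 5
Reactants: 6 potassium tert-butoxide; 7 trichloroethylene
Product: 8 tert-butyl (E)-1,2-dichlorovinyl ether
Conditions: THF, −78 °C → rt
Reagents that add atoms: none
Why: Greene synthesis of a 1,2-dichlorovinyl ether: base turns 7 into dichloroacetylene and tert-butoxide adds to it in the trans sense.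

Step 6
Reactants: 8 tert-butyl (E)-1,2-dichlorovinyl ether; 5 triethyl({(2S)-6-methyl-2-[(2S)-oxiran-2-yl]hept-5-en-2-yl}oxy)silane
Product: 10 (4S,5S)-1-tert-butoxy-5,9-dimethyl-5-(triethylsilyloxy)dec-8-en-1-yn-4-ol, via lithium tert-butoxyacetylide 9 (not isolated)
Conditions: 8, n-BuLi (2.1 equiv), THF, −78 → −40 °C; then BF3·OEt2, 5, −78 °C
Reagents that add atoms: none
Why: Elimination and chlorine–lithium exchange give the lithium alkoxyacetylide, which opens the epoxide at its unhindered CH2 under BF3 activation (Yamaguchi alkynylation); no stereocenter is touched.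

Step 7
Reactants: 10 (4S,5S)-1-tert-butoxy-5,9-dimethyl-5-(triethylsilyloxy)dec-8-en-1-yn-4-ol; 7 trichloroethylene
Product: 11 (4S,5S)-1-tert-butoxy-4-[(E)-1,2-dichlorovinyloxy]-5,9-dimethyl-5-(triethylsilyloxy)dec-8-en-1-yne
Conditions: KH (2.2 equiv), THF, 0 °C; then 7, −40 °C → rt
Reagents that add atoms: none
Why: Greene dichlorovinyl ether synthesis on the secondary alkoxide (addition to dichloroacetylene formed in the flask); the alkynyl ether and the silyl ether are stable to base.

Step 8
Reactants: 11 (4S,5S)-1-tert-butoxy-4-[(E)-1,2-dichlorovinyloxy]-5,9-dimethyl-5-(triethylsilyloxy)dec-8-en-1-yne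
Product: 13 (4S,5S)-1-tert-butoxy-5,9-dimethyl-4-(prop-1-yn-1-yloxy)-5-(triethylsilyloxy)dec-8-en-1-yne, via lithium alkynyl ether 12 (not isolated)
Conditions: n-BuLi (2.2 equiv), THF, −78 → −40 °C; then MeI, HMPA, −78 → 20 °C (kept below 30 °C)
Reagents that add atoms: iodomethane, CI
Why: Greene alkynyl ether synthesis: elimination and chlorine–lithium exchange give the lithium alkynyl ether, which is C-methylated; the low temperature keeps the tert-butyl alkynyl ether intact.

Step 9
Reactants: 13 (4S,5S)-1-tert-butoxy-5,9-dimethyl-4-(prop-1-yn-1-yloxy)-5-(triethylsilyloxy)dec-8-en-1-yne; 14 1,1-dimethoxyethene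
Product: 19 (2S)-4-methoxy-7-methyl-2-[(2S)-6-methyl-2-(triethylsilyloxy)hept-5-en-2-yl]-2,3-dihydro-1-benzofuran-6-ol, via aldoketene 15 (not isolated), via bicyclic cyclobutenone 16 (not isolated), via vinylketene 17 (not isolated), via dimethyl ketal 18 (not isolated)
Conditions: PhMe (5 mM), 80 °C; then 14 (5 equiv), sealed tube, 110 °C; then AcOH/THF/H2O, rt
Reagents that add atoms: none
Why: Proposed new method: at 80 °C the tert-butyl alkynyl ether should lose isobutene by a retro-ene reaction to give aldoketene 15, whose C=C adds across the tethered propynyl ether in an intramolecular [2+2] cycloaddition (ketene carbon C6 to the nucleophilic alkyne carbon C7, C3a to the oxygen-bearing C7a) to give cyclobutenone 16; at 110 °C 16 should open in a 4π electrocyclic step to vinylketene 17, which is attacked at C6 by the CH2 of 14 (C5) and then closes from C3a onto the dioxocarbenium carbon (C4) to give 18, and loss of methanol with enolization gives arene 19. The closest known reaction types are ketene generation from tert-butyl alkynyl ethers with intramolecular capture, the ketene/alkoxyalkyne [2+2] route to 3-alkoxycyclobutenones, the Danheiser benzannulation of cyclobutenone-derived vinylketenes and the formal [4+2] annulation of vinylketenes with enamines; their union in one flask with an oxygen-tethered alkynyl ether and a ketene acetal is not described. The dihydrofuran closes through the C3a–C7a bond of the [2+2] step (three-atom tether, fused bicyclo[3.2.0] mode), the four-membered ring is temporary and its C6–C3a bond is cut again, and the six-membered ring closes by a polar formal [4+2] whose second bond is a 6-endo attack of the enol ether carbon C3a. No new stereocenter survives (C3a is sp3 only in 16 and 18), and C2 and the carbinol carbon are not touched. The step needs the uncrossed regiochemistry of the [2+2], secured by the polarity of the alkynyl ether and by the short tether, and ketene formation from the tert-butyl ether before the secondary alkynyl ether fragments, secured by the lower retro-ene temperature of tert-butyl ethers; high dilution and late addition of 14 keep 15 from dimerizing or being captured between molecules. The 6-hydroxy-4-methoxy pattern follows from the ketene oxygen and the acetal carbon, and the mild aqueous acid at the end cleaves any aryl orthoacetate formed from 19 and excess 14.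

Step 10
Reactants: 19 (2S)-4-methoxy-7-methyl-2-[(2S)-6-methyl-2-(triethylsilyloxy)hept-5-en-2-yl]-2,3-dihydro-1-benzofuran-6-ol
Product: 20 1-{(2S)-6-hydroxy-4-methoxy-7-methyl-2-[(2S)-6-methyl-2-(triethylsilyloxy)hept-5-en-2-yl]-2,3-dihydro-1-benzofuran-5-yl}-2-methylpropan-1-one
Conditions: i-PrCOCl, TiCl4, CH2Cl2, −78 °C
Reagents that add atoms: 2-methylpropanoyl chloride, CC(C)C(=O)Cl
Why: Friedel–Crafts acylation at C5, the only free ring position (ortho to O6 and O4, para to O1), directed by the titanium phenoxide; the low temperature is chosen to spare the silyl ether and the alkene.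

Step 11
Reactants: 20 1-{(2S)-6-hydroxy-4-methoxy-7-methyl-2-[(2S)-6-methyl-2-(triethylsilyloxy)hept-5-en-2-yl]-2,3-dihydro-1-benzofuran-5-yl}-2-methylpropan-1-one
Product: 21 1-{(2S)-4-methoxy-7-methyl-6-[(2-methylbut-3-en-2-yl)oxy]-2-[(2S)-6-methyl-2-(triethylsilyloxy)hept-5-en-2-yl]-2,3-dihydro-1-benzofuran-5-yl}-2-methylpropan-1-one
Conditions: Pd(PPh3)4 (5 mol%), tert-butyl 2-methylbut-3-en-2-yl carbonate, THF, 0 °C
Reagents that add atoms: tert-butyl 2-methylbut-3-en-2-yl carbonate, CC(C)(C)OC(=O)OC(C)(C)C=C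
Why: Tsuji–Trost O-allylation: the phenoxide attacks the more substituted terminus of the 1,1-dimethylallyl palladium complex and gives the tertiary (reverse-prenyl) aryl ether at O6, the only free hydroxyl.

Step 12
Reactants: 21 1-{(2S)-4-methoxy-7-methyl-6-[(2-methylbut-3-en-2-yl)oxy]-2-[(2S)-6-methyl-2-(triethylsilyloxy)hept-5-en-2-yl]-2,3-dihydro-1-benzofuran-5-yl}-2-methylpropan-1-one
Product: 22 (2S,7S)-4-methoxy-7-methyl-7-(3-methylbut-2-en-1-yl)-5-(2-methylpropanoyl)-2-[(2S)-6-methyl-2-(triethylsilyloxy)hept-5-en-2-yl]-2,3-dihydro-1-benzofuran-6(7H)-one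
Conditions: PhMe, 110 °C
Reagents that add atoms: none
Why: Aromatic Claisen rearrangement ([3,3] shift) onto the methyl-bearing ortho carbon C7, which dearomatizes the ring; the shift to C7 rather than to acyl-bearing C5 keeps the methoxy-enone/acyl conjugation in the product, and the allyl unit should be delivered to the ring face anti to the C2 substituent, which sets C7 as S (substrate control by a remote center, expected to be modest).

Step 13
Reactants: 22 (2S,7S)-4-methoxy-7-methyl-7-(3-methylbut-2-en-1-yl)-5-(2-methylpropanoyl)-2-[(2S)-6-methyl-2-(triethylsilyloxy)hept-5-en-2-yl]-2,3-dihydro-1-benzofuran-6(7H)-one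
Product: 23 (2S,7S)-4-hydroxy-7-methyl-7-(3-methylbut-2-en-1-yl)-5-(2-methylpropanoyl)-2-[(2S)-6-methyl-2-(triethylsilyloxy)hept-5-en-2-yl]-2,3-dihydro-1-benzofuran-6(7H)-one (enol form of the β-triketone)
Conditions: LiCl, DMF, 80 °C; then cold 0.5 M HCl
Reagents that add atoms: none
Why: SN2 demethylation by chloride of the methyl enol ether of a β-triketone (the triketonate is a carboxylate-like leaving group); the non-hydrolytic conditions leave the dihydrofuran vinylogous ester, and so the position of O1, untouched.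

Step 14
Reactants: 23 (2S,7S)-4-hydroxy-7-methyl-7-(3-methylbut-2-en-1-yl)-5-(2-methylpropanoyl)-2-[(2S)-6-methyl-2-(triethylsilyloxy)hept-5-en-2-yl]-2,3-dihydro-1-benzofuran-6(7H)-one
Product: 24 (2S,5R,7S)-7-methyl-5,7-bis(3-methylbut-2-en-1-yl)-5-(2-methylpropanoyl)-2-[(2S)-6-methyl-2-(triethylsilyloxy)hept-5-en-2-yl]-2,3-dihydro-1-benzofuran-4,6(5H,7H)-dione
Conditions: Pd(PPh3)4 (5 mol%), tert-butyl 2-methylbut-3-en-2-yl carbonate, THF, 0 → 40 °C
Reagents that add atoms: tert-butyl 2-methylbut-3-en-2-yl carbonate, CC(C)(C)OC(=O)OC(C)(C)C=C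
Why: Tsuji–Trost prenylation of the β-triketone: O-allylation followed by [3,3] shift and direct C-attack at the primary allyl terminus both converge on the C5 prenyl compound, and the allyl unit should enter anti to the larger C7 substituent (prenyl), syn to the C7 methyl, which sets C5 as R.

Step 15
Reactants: 24 (2S,5R,7S)-7-methyl-5,7-bis(3-methylbut-2-en-1-yl)-5-(2-methylpropanoyl)-2-[(2S)-6-methyl-2-(triethylsilyloxy)hept-5-en-2-yl]-2,3-dihydro-1-benzofuran-4,6(5H,7H)-dione
Product: 25 (2S,5R,7S)-2-[(2S)-2-hydroxy-6-methylhept-5-en-2-yl]-7-methyl-5,7-bis(3-methylbut-2-en-1-yl)-5-(2-methylpropanoyl)-2,3-dihydro-1-benzofuran-4,6(5H,7H)-dione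
Conditions: HF·pyridine, pyridine, THF, 0 °C
Reagents that add atoms: none
Why: Fluoride cleavage of the tertiary triethylsilyl ether under buffered, non-basic conditions that should spare the non-enolizable triketone and the alkenes.

**Compound list**

1 | nerol, (2Z)-3,7-dimethylocta-2,6-dien-1-ol | CC(C)=CCC/C(C)=C\CO | starting material
2 | [(2R,3S)-3-methyl-3-(4-methylpent-3-en-1-yl)oxiran-2-yl]methanol | OC[C@H]1O[C@@]1(C)CCC=C(C)C | intermediate
3 | (2S,3S)-3,7-dimethyloct-6-ene-1,2,3-triol | CC(C)=CCC[C@](C)(O)[C@@H](O)CO | intermediate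
4 | (2S)-6-methyl-2-[(2S)-oxiran-2-yl]hept-5-en-2-ol | CC(C)=CCC[C@](C)(O)[C@@H]1CO1 | intermediate
5 | triethyl({(2S)-6-methyl-2-[(2S)-oxiran-2-yl]hept-5-en-2-yl}oxy)silane | CC(C)=CCC[C@](C)(O[Si](CC)(CC)CC)[C@@H]1CO1 | intermediate
6 | potassium tert-butoxide | CC(C)(C)[O-].[K+] | starting material
7 | trichloroethylene | ClC=C(Cl)Cl | starting material
8 | tert-butyl (E)-1,2-dichlorovinyl ether | Cl/C=C(Cl)\OC(C)(C)C | intermediate
9 | lithium tert-butoxyacetylide | [Li]C#COC(C)(C)C | intermediate
10 | (4S,5S)-1-tert-butoxy-5,9-dimethyl-5-(triethylsilyloxy)dec-8-en-1-yn-4-ol | CC(C)=CCC[C@](C)(O[Si](CC)(CC)CC)[C@@H](O)CC#COC(C)(C)C | intermediate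
11 | (4S,5S)-1-tert-butoxy-4-[(E)-1,2-dichlorovinyloxy]-5,9-dimethyl-5-(triethylsilyloxy)dec-8-en-1-yne | CC(C)=CCC[C@](C)(O[Si](CC)(CC)CC)[C@@H](O/C(Cl)=C\Cl)CC#COC(C)(C)C | intermediate
12 | lithium alkynyl ether, lithium salt of (4S,5S)-1-tert-butoxy-4-(ethynyloxy)-5,9-dimethyl-5-(triethylsilyloxy)dec-8-en-1-yne | CC(C)=CCC[C@](C)(O[Si](CC)(CC)CC)[C@@H](OC#C[Li])CC#COC(C)(C)C | intermediate
13 | (4S,5S)-1-tert-butoxy-5,9-dimethyl-4-(prop-1-yn-1-yloxy)-5-(triethylsilyloxy)dec-8-en-1-yne | CC(C)=CCC[C@](C)(O[Si](CC)(CC)CC)[C@@H](OC#CC)CC#COC(C)(C)C | intermediate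
14 | 1,1-dimethoxyethene | C=C(OC)OC | starting material
15 | aldoketene, (4S,5S)-5,9-dimethyl-4-(prop-1-yn-1-yloxy)-5-(triethylsilyloxy)deca-1,8-dien-1-one | CC(C)=CCC[C@](C)(O[Si](CC)(CC)CC)[C@@H](OC#CC)CC=C=O | intermediate
16 | bicyclic cyclobutenone, (3S)-7-methyl-3-[(2S)-6-methyl-2-(triethylsilyloxy)hept-5-en-2-yl]-2-oxabicyclo[3.2.0]hept-1(7)-en-6-one (both C5 epimers) | CC(C)=CCC[C@](C)(O[Si](CC)(CC)CC)[C@@H]1CC2C(=O)C(C)=C2O1 | intermediate
17 | vinylketene, 2-{(5S)-5-[(2S)-6-methyl-2-(triethylsilyloxy)hept-5-en-2-yl]-4,5-dihydrofuran-2-yl}prop-1-en-1-one | CC(C)=CCC[C@](C)(O[Si](CC)(CC)CC)[C@@H]1CC=C(O1)C(C)=C=O | intermediate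
18 | dimethyl ketal, (2S)-4,4-dimethoxy-7-methyl-2-[(2S)-6-methyl-2-(triethylsilyloxy)hept-5-en-2-yl]-3,3a,4,5-tetrahydro-1-benzofuran-6(2H)-one (both C3a epimers) | CC(C)=CCC[C@](C)(O[Si](CC)(CC)CC)[C@@H]1CC2C(OC)(OC)CC(=O)C(C)=C2O1 | intermediate
19 | (2S)-4-methoxy-7-methyl-2-[(2S)-6-methyl-2-(triethylsilyloxy)hept-5-en-2-yl]-2,3-dihydro-1-benzofuran-6-ol | CC(C)=CCC[C@](C)(O[Si](CC)(CC)CC)[C@@H]1Cc2c(OC)cc(O)c(C)c2O1 | intermediate
20 | 1-{(2S)-6-hydroxy-4-methoxy-7-methyl-2-[(2S)-6-methyl-2-(triethylsilyloxy)hept-5-en-2-yl]-2,3-dihydro-1-benzofuran-5-yl}-2-methylpropan-1-one | CC(C)=CCC[C@](C)(O[Si](CC)(CC)CC)[C@@H]1Cc2c(OC)c(C(=O)C(C)C)c(O)c(C)c2O1 | intermediate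
21 | 1-{(2S)-4-methoxy-7-methyl-6-[(2-methylbut-3-en-2-yl)oxy]-2-[(2S)-6-methyl-2-(triethylsilyloxy)hept-5-en-2-yl]-2,3-dihydro-1-benzofuran-5-yl}-2-methylpropan-1-one | CC(C)=CCC[C@](C)(O[Si](CC)(CC)CC)[C@@H]1Cc2c(OC)c(C(=O)C(C)C)c(OC(C)(C)C=C)c(C)c2O1 | intermediate
22 | (2S,7S)-4-methoxy-7-methyl-7-(3-methylbut-2-en-1-yl)-5-(2-methylpropanoyl)-2-[(2S)-6-methyl-2-(triethylsilyloxy)hept-5-en-2-yl]-2,3-dihydro-1-benzofuran-6(7H)-one | CC(C)=CCC[C@](C)(O[Si](CC)(CC)CC)[C@@H]1CC2=C(O1)[C@](C)(CC=C(C)C)C(=O)C(C(=O)C(C)C)=C2OC | intermediate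
23 | (2S,7S)-4-hydroxy-7-methyl-7-(3-methylbut-2-en-1-yl)-5-(2-methylpropanoyl)-2-[(2S)-6-methyl-2-(triethylsilyloxy)hept-5-en-2-yl]-2,3-dihydro-1-benzofuran-6(7H)-one | CC(C)=CCC[C@](C)(O[Si](CC)(CC)CC)[C@@H]1CC2=C(O1)[C@](C)(CC=C(C)C)C(=O)C(C(=O)C(C)C)=C2O | intermediate
24 | (2S,5R,7S)-7-methyl-5,7-bis(3-methylbut-2-en-1-yl)-5-(2-methylpropanoyl)-2-[(2S)-6-methyl-2-(triethylsilyloxy)hept-5-en-2-yl]-2,3-dihydro-1-benzofuran-4,6(5H,7H)-dione | CC(C)=CCC[C@](C)(O[Si](CC)(CC)CC)[C@@H]1CC2=C(O1)[C@](C)(CC=C(C)C)C(=O)[C@](CC=C(C)C)(C(=O)C(C)C)C2=O | intermediate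
25 | (2S,5R,7S)-2-[(2S)-2-hydroxy-6-methylhept-5-en-2-yl]-7-methyl-5,7-bis(3-methylbut-2-en-1-yl)-5-(2-methylpropanoyl)-2,3-dihydro-1-benzofuran-4,6(5H,7H)-dione | CC(C)=CCC[C@](C)(O)[C@@H]1CC2=C(O1)[C@](C)(CC=C(C)C)C(=O)[C@](CC=C(C)C)(C(=O)C(C)C)C2=O | target

**Totals**

Total step count: 15. Longest linear sequence: 14 steps (steps 1–4 and 6–15; step 5 prepares a reagent branch).

**Steps most likely to fail**

Step 9 (Proposed new method). The vinylketene may be diverted by the ketene acetal into stable [2+2] adducts or open-chain acylation products instead of closing the six-membered ring. Before that, the first ketene may dimerize, or the secondary alkynyl ether may fragment. The fallback sets out from 13 and comes back at 19. Compound 13 is heated alone in dilute toluene (80 °C) and the bicyclic cyclobutenone 16 is isolated. It is then used in the long-established thermal benzannulation of a cyclobutenone with a silyloxyalkyne (PhMe, 110 °C). The alkyne is (triisopropylsilyloxy)ethyne F1, made from lithium acetylide by oxidation to the ynolate with LiOOt-Bu and O-silylation with i-Pr3SiOTf. Here the ketene oxygen ends on C4 and the silyloxy group on C6, so the product should be (2S)-7-methyl-2-[(2S)-6-methyl-2-(triethylsilyloxy)hept-5-en-2-yl]-6-(triisopropylsilyloxy)-2,3-dihydro-1-benzofuran-4-ol F2. Methylation (MeI, K2CO3, acetone) gives triisopropyl({(2S)-4-methoxy-7-methyl-2-[(2S)-6-methyl-2-(triethylsilyloxy)hept-5-en-2-yl]-2,3-dihydro-1-benzofuran-6-yl}oxy)silane F3. Buffered fluoride (Bu4NF, AcOH, THF, 0 °C) then cleaves only the aryl silyl ether and returns 19.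

Step 12. The [3,3] shift may go in part to the acyl-bearing ortho carbon C5 or move on by a Cope shift to C3a, and facial selectivity at C7 may be poor because the controlling center at C2 is remote. The fallback sets out from 20 and comes back at 22. It is an intermolecular alkylative dearomatization of the kind used for acylphloroglucinols. The phenoxide of 20 is C-prenylated at C7, ortho to the phenoxide oxygen, with 1-bromo-3-methylbut-2-ene, using either LiN(SiMe3)2 in toluene or CsOH·H2O with a cinchona-derived quaternary ammonium bromide in CH2Cl2 at low temperature. In the second variant a chiral ion-pairing catalyst, not the C2 center, selects the face. Compounds outside the list: none F0.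

Step 14. O-alkylated material may fail to move to carbon, the branched (reverse-prenyl) isomer may form at C5, the triketone product may suffer retro-Claisen cleavage, and the face selectivity relative to C7 may be low. The fallback sets out from 23 and comes back at 24. O-Allylation (allyl bromide, K2CO3, acetone) gives (2S,7S)-4-(allyloxy)-7-methyl-7-(3-methylbut-2-en-1-yl)-5-(2-methylpropanoyl)-2-[(2S)-6-methyl-2-(triethylsilyloxy)hept-5-en-2-yl]-2,3-dihydro-1-benzofuran-6(7H)-one F4. Thermal Claisen rearrangement (PhMe, 110 °C), regiospecific for C5 and again anti to the C7 prenyl group, gives (2S,5R,7S)-7-methyl-7-(3-methylbut-2-en-1-yl)-5-(2-methylpropanoyl)-5-(prop-2-en-1-yl)-2-[(2S)-6-methyl-2-(triethylsilyloxy)hept-5-en-2-yl]-2,3-dihydro-1-benzofuran-4,6(5H,7H)-dione F5. Cross-metathesis with 2-methyl-2-butene (second-generation Grubbs catalyst, CH2Cl2, 40 °C) turns allyl into prenyl; the trisubstituted alkenes only exchange degenerately.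

**Further compounds**

F1 | step 9 | (triisopropylsilyloxy)ethyne | C#CO[Si](C(C)C)(C(C)C)C(C)C
F2 | step 9 | (2S)-7-methyl-2-[(2S)-6-methyl-2-(triethylsilyloxy)hept-5-en-2-yl]-6-(triisopropylsilyloxy)-2,3-dihydro-1-benzofuran-4-ol | CC(C)=CCC[C@](C)(O[Si](CC)(CC)CC)[C@@H]1Cc2c(O)cc(O[Si](C(C)C)(C(C)C)C(C)C)c(C)c2O1
F3 | step 9 | triisopropyl({(2S)-4-methoxy-7-methyl-2-[(2S)-6-methyl-2-(triethylsilyloxy)hept-5-en-2-yl]-2,3-dihydro-1-benzofuran-6-yl}oxy)silane | CC(C)=CCC[C@](C)(O[Si](CC)(CC)CC)[C@@H]1Cc2c(OC)cc(O[Si](C(C)C)(C(C)C)C(C)C)c(C)c2O1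
F0 | step 12 | none | none
F4 | step 14 | (2S,7S)-4-(allyloxy)-7-methyl-7-(3-methylbut-2-en-1-yl)-5-(2-methylpropanoyl)-2-[(2S)-6-methyl-2-(triethylsilyloxy)hept-5-en-2-yl]-2,3-dihydro-1-benzofuran-6(7H)-one | CC(C)=CCC[C@](C)(O[Si](CC)(CC)CC)[C@@H]1CC2=C(O1)[C@](C)(CC=C(C)C)C(=O)C(C(=O)C(C)C)=C2OCC=C
F5 | step 14 | (2S,5R,7S)-7-methyl-7-(3-methylbut-2-en-1-yl)-5-(2-methylpropanoyl)-5-(prop-2-en-1-yl)-2-[(2S)-6-methyl-2-(triethylsilyloxy)hept-5-en-2-yl]-2,3-dihydro-1-benzofuran-4,6(5H,7H)-dione | CC(C)=CCC[C@](C)(O[Si](CC)(CC)CC)[C@@H]1CC2=C(O1)[C@](C)(CC=C(C)C)C(=O)[C@](CC=C)(C(=O)C(C)C)C2=O
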